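The data were generated by integration for an exercise; noise was put on by code.

A small charge of free enzyme, 0.0069 mol%, has to carry each of these flasks, so count per enzyme. You asked for a quick number, and here it is.

| flask | starting material | second substrate | free enzyme | temperature | remark | time |
|---|---|---|---|---|---|---|
| Wednesday's | 0.050 M | 1.3 equiv | 0.0069 mol% | −8 °C | run made earlier |  |
| Monday's | 0.075 M | 1.3 equiv | 0.0069 mol% | 20 °C | run made earlier |  |
| dawn | 0.10 M | 1.30 equiv | 0.0069 mol% | −20 °C |  | 40 min |
| summer | 0.10 M | 1.30 equiv | 0.0069 mol% | 30 °C |  | 40 min |
| spring | 0.10 M | 1.30 equiv | 0.0069 mol% | 5 °C |  | 40 min |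

| run | time / min | target / % | starting material / % |
|---|---|---|---|
| Wednesday's | 3.00 | 0.6 | 98.2 |
| Wednesday's | 6.00 | 1.0 | 98.1 |
| Wednesday's | 8.00 | 2.0 | 97.4 |
| Wednesday's | 12.0 | 3.4 | 96.7 |
| Wednesday's | 15.0 | 4.3 | 95.7 |
| Monday's | 0.250 | 0.5 | 98.6 |
| Monday's | 0.833 | 2.8 | 95.5 |
| Monday's | 1.50 | 5.3 | 93.6 |
| Monday's | 3.00 | 10.1 | 88.6 |
| Monday's | 4.00 | 14.4 | 86.2 |

(standard deviation of a reading: 0.5 percentage points)

- which flask leads in amount of target, in percent of the starting material charged ("all alike" within 1.5 percentage points) (dawn / summer / spring / all alike)
- how much target is there at the end, in percent of the starting material charged: dawn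
- how much target is there at the end, in percent of the starting material charged: summer
- how much target is there at the end, in percent of the starting material charged: spring

- amounts and yields of first product count crystals too
- given per volume of solution although it is solid: crystals
- the numbers in the tables scatter with a standard deviation of 0.5 percentage points
- what may be going on: second substrate + loaded enzyme <-> second complex; free enzyme <-> dormant form; first complex -> loaded enzyme + first product; crystals <-> first product; starting material + free enzyme <-> first complex; free enzyme -> unfolded enzyme; second complex -> free enzyme + target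

I take one concentration to set the order of the rate: that of the enzyme. Suppose the enzyme stays full of starting material. Then the rate is N times the enzyme concentration, where N is the turnover frequency, target made per charged enzyme per minute. The rate is then zero order in starting material. The loading is a share of the starting material, so each minute's target, as a share of the charge, is N times the loading. This is my commitment, not a finding. Monday's target rises straight to 14.4%, but that is little conversion, and the two runs differ in concentration as well as temperature.

Wednesday's last reading gives N = 41.5 /min at −8 °C. Monday's gives 522 /min at 20 °C. Together they give an activation energy E of 58.4 kJ/mol. At 5 °C that puts N at 143 /min, and this is spring's turnover frequency. Over 40 min, spring then makes 39.6%. The same line gives dawn 3.27%. On that line summer needs 12.6 min for its whole charge, less than its 40 min, so I expect summer to lead and to finish.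

Your forecast also has summer leading, with 2% at dawn, 80% in summer and 28% in spring. On summer it says: “Unfolding is unmeasured and could cap this”. We part on spring, where I stand higher, and on summer, where I see the charge finished.

The flasks give 2.58% at dawn, 99.7% in summer and 37.9% in spring, so summer leads.

    second substrate + loaded enzyme ⇌ second complex (K = 12.0 /M, k = 4.50 × 10⁵ /M/min, Ea = 19.0 kJ/mol, ΔH = 5.00 kJ/mol)
    free enzyme ⇌ dormant form (K = 0.830, k = 1.10 /min, Ea = 83.0 kJ/mol, ΔH = −88.0 kJ/mol)
    first complex → loaded enzyme + first product (k = 2900 /min, Ea = 70.0 kJ/mol)
    crystals ⇌ first product, rate k4*(cs4 - [first product]) while solid is left; crystals form when [first product] > cs4 (solubility = 13.0 mM, k = 15.0 /min)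
    starting material + free enzyme ⇌ first complex (K = 17.0 /M, k = 18000 /M/s, Ea = 23.0 kJ/mol, ΔH = −33.0 kJ/mol)
    free enzyme → unfolded enzyme (k = 7.90 × 10⁻⁴ /min, Ea = 278 kJ/mol)
    second complex → free enzyme + target (k = 22000 /min, Ea = 69.0 kJ/mol)
    (constants at 30 °C)

Summer's unfolded enzyme stands at 1.43% of the catalyst at 40.0 min. Spring's target lies 1.7 percentage points below the 39.6% that N gave. In spring, first complex, the resting state of the round, holds 45.1% of the catalyst at the end, and the dormant form holds 28.9%. Now take the neighbouring flask: spring with its loading cut to 0.0017 mol%, about a quarter. Spring's N times that loading and 40 min gives 9.72%. That neighbour gives 9.82%, with 90% of its starting material still unbound and first complex at 51.5% of the catalyst.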